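Retrosynthetic cuts, in order: aryl O–Si; Z-alkene back to the alkyne; C5=C6 back to C5H–C6H2; the two O–CH3 bonds; the C2–CH2 bond to the benzofuran; the C5–O bond; the C4–O bond (back to a phenol); ArCH2–C≡C back to ArCHO + HC≡CPh.
Enabling feature: C4 is the only stereocentre. It is stereogenic only because the two arms of the cyclohexa-2,5-dienone ring differ (C2 bears the CH2-benzofuran, C5 bears OMe). Without these two groups the ring is a 4-hydroxy-4-alkyl dienone with a mirror plane through C1 and C4, and its C4 oxygen sits next to C5.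
Forward, carbocycle: the six-membered ring is the arene of 4-hydroxybenzaldehyde, dearomatised to the achiral para-quinol; a temporary 1,3-dioxolane ring is closed from the C4 oxygen onto C5, then C2 is iodinated.
Forward, benzofuran: a pyranone ring is built by Pechmann condensation and contracted to the furan ring by Perkin rearrangement; CO2H is taken to CH2Cl and then CH2ZnCl.
The fragments are joined at C2–CH2 (Negishi); acetal cleavage, double O-methylation, C5–C6 dehydrogenation, semihydrogenation and desilylation complete the target.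
Stereochemistry: a chiral phosphoric acid picks one of the two enantiotopic enone arms in the dioxolane closure and so fixes C4 as R; C5 and the acetal carbon are transient; the Z-alkene comes from syn addition of H2.

Key step: step 4

Notation: the carbocycle keeps the target numbering throughout (C1 carbonyl, C2 bearing the side chain, C4 quaternary, C5 oxygenated); ArCH2 = [6-methoxy-3-phenyl-5-(triisopropylsilyloxy)-1-benzofuran-2-yl]methyl.
Catalyst: the phosphoric acid enantiomer that selects the arm drawn for 9 is meant; the sense of induction must be assigned on the first run.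

Step 1
Reactants: 1 4-hydroxybenzaldehyde; 2 phenylacetylene
Product: 4 4-(1-hydroxy-3-phenylprop-2-yn-1-yl)phenol (racemic), via phenylethynylmagnesium bromide 3 (not isolated)
Conditions: 2 (2.5 equiv), EtMgBr (2.4 equiv), THF, 0 °C to rt; then 1, THF, 0 °C to rt; aq NH4Cl
Reagents that add atoms: none
Why: Addition of an alkynyl Grignard reagent to an aldehyde, in which one equivalent of 3 is spent on the phenol proton so that no protecting group is needed, and the carbinol centre forms as a racemate that step 2 erases.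

Step 2
Reactants: 4 4-(1-hydroxy-3-phenylprop-2-yn-1-yl)phenol
Product: 5 4-(3-phenylprop-2-yn-1-yl)phenol
Conditions: Et3SiH (3 equiv), TFA, CH2Cl2, -20 to 0 °C, 4 added slowly to the premixed reagents
Reagents that add atoms: none
Why: Ionic hydrogenation (silane/Brønsted acid deoxygenation), in which the cation stabilised by the para-hydroxyphenyl and alkynyl groups forms readily and should accept hydride at the benzylic carbon, keeping the aryl-conjugated alkyne instead of forming an allene.

Step 3
Reactants: 5 4-(3-phenylprop-2-yn-1-yl)phenol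
Product: 6 4-hydroxy-4-(3-phenylprop-2-yn-1-yl)cyclohexa-2,5-dien-1-one (achiral para-quinol)
Conditions: PhI(OAc)2 (1.1 equiv), MeCN/H2O 3:1, 0 °C
Reagents that add atoms: water, O
Why: Hypervalent-iodine oxidative dearomatisation of a para-alkylphenol, in which water captures the para carbon of the activated phenol to give the 4-hydroxy dienone, a compound with a mirror plane through C1 and C4.

Step 4
Reactants: 6 4-hydroxy-4-(3-phenylprop-2-yn-1-yl)cyclohexa-2,5-dien-1-one; 7 isobutyraldehyde
Product: 9 (2R,3aS,7aR)-2-isopropyl-7a-(3-phenylprop-2-yn-1-yl)-3a,7a-dihydro-1,3-benzodioxol-5(4H)-one (cis-fused dioxolane enone; C4 R and C5 S in carbocycle numbering; isopropyl exo), via quinol isobutyraldehyde hemiacetal 8 (not isolated)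
Conditions: 7 (3 equiv), 3,3'-bis(2,4,6-triisopropylphenyl)-1,1'-binaphthyl-2,2'-diyl hydrogen phosphate (10 mol %, enantiomer chosen for the C4 configuration of 9), 4 Å MS, ClCH2CH2Cl, 40 °C
Reagents that add atoms: none
Why: The tertiary C4–OH of 6 adds reversibly to 7 to give hemiacetal 8; in a hydrogen-bonded complex the acidic proton of the phosphoric acid activates the C1 carbonyl while the phosphoryl oxygen accepts the hemiacetal O–H, and that oxygen adds to C5 (oxa-Michael), after which C6 is protonated. The closest known reaction type is the chiral phosphoric acid-catalysed acetalisation/oxa-Michael cascade that desymmetrises para-quinols and para-peroxyquinols with aldehydes. The one ring formed, the 1,3-dioxolane (C4, O, CH, O, C5), closes in the 5-exo-trig mode. C4 becomes stereogenic (R) through the catalyst's choice of one of the two enantiotopic enone arms; C5 (S) follows from the short O–CH–O tether, which can deliver oxygen only to the ring face that already bears the C4 oxygen (cis fusion); the acetal carbon (R, isopropyl exo on the convex face) is settled by the faster-cyclising hemiacetal epimer under rapid equilibration and is irrelevant because it leaves in step 14. The step needs only arm selectivity: the mirror plane of 6 makes both β-carbons chemically identical, so no regiochemical question arises, and after one addition no hydroxyl is left to attack the second enone.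

Step 5
Reactants: 9 cis-fused dioxolane enone
Product: 10 (2R,3aS,7aR)-6-iodo-2-isopropyl-7a-(3-phenylprop-2-yn-1-yl)-3a,7a-dihydro-1,3-benzodioxol-5(4H)-one (iodine on C2 of the carbocycle)
Conditions: I2 (2 equiv), pyridine/CH2Cl2 1:1, 0 °C to rt, dark; aq Na2S2O3
Reagents that add atoms: iodine, II
Why: Baylis–Hillman-type α-iodination of an enone (reversible pyridine addition at C3, iodination at C2, elimination), which can act only on the remaining C2=C3 arm, uses a base too weak to open the β-alkoxy ketone, and makes C4 stereogenic independently of the C5–O bond from here on.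

Step 6
Reactants: 11 ethyl benzoylacetate
Product: 12 ethyl 2-chloro-3-oxo-3-phenylpropanoate (racemic)
Conditions: SO2Cl2 (1.05 equiv), CH2Cl2, 0 °C to rt
Reagents that add atoms: sulfuryl chloride, O=S(=O)(Cl)Cl
Why: Electrophilic α-chlorination of the enolised β-keto ester, which installs the halogen needed in step 8 before the electron-rich arene is present and so removes any competition from ring halogenation.

Step 7
Reactants: 12 ethyl 2-chloro-3-oxo-3-phenylpropanoate; 13 2-methoxyhydroquinone
Product: 14 3-chloro-6-hydroxy-7-methoxy-4-phenylcoumarin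
Conditions: H2SO4 (75% aq), 0 °C to rt
Reagents that add atoms: none
Why: Pechmann condensation, in which the arene carbon of 13 that is para to OMe and ortho to the C4 hydroxyl is the most activated and least hindered site, so the ketone carbon is attacked there and that hydroxyl lactonises to give the 6-hydroxy-7-methoxy pattern.

Step 8
Reactants: 14 3-chloro-6-hydroxy-7-methoxy-4-phenylcoumarin
Product: 16 5-hydroxy-6-methoxy-3-phenyl-1-benzofuran-2-carboxylic acid, via ring-opened chlorocinnamic acid 15 (not isolated)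
Conditions: NaOH (aq)/EtOH, reflux, N2; then aq HCl to pH 2
Reagents that add atoms: sodium hydroxide, [Na+].[OH-]
Why: Perkin rearrangement (coumarin to benzofuran ring contraction), in which hydroxide opens the lactone to 15 and its phenoxide displaces the vinylic chloride by addition–elimination, so coumarin C3 becomes benzofuran C2 bearing CO2H and coumarin C4 becomes C3 bearing phenyl.

Step 9
Reactants: 16 5-hydroxy-6-methoxy-3-phenyl-1-benzofuran-2-carboxylic acid
Product: 17 methyl 5-hydroxy-6-methoxy-3-phenyl-1-benzofuran-2-carboxylate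
Conditions: MeOH, H2SO4 (cat.), reflux
Reagents that add atoms: methanol, CO
Why: Fischer esterification, which converts only the carboxylic acid and leaves the phenol free for the next step.

Step 10
Reactants: 17 methyl 5-hydroxy-6-methoxy-3-phenyl-1-benzofuran-2-carboxylate
Product: 18 methyl 6-methoxy-3-phenyl-5-(triisopropylsilyloxy)-1-benzofuran-2-carboxylate
Conditions: i-Pr3SiCl, imidazole, DMF, rt
Reagents that add atoms: chlorotriisopropylsilane, CC(C)[Si](Cl)(C(C)C)C(C)C
Why: Phenol silylation, with the triisopropylsilyl group chosen because its aryl ether should survive hydride, zinc, the aqueous acid of step 14, MeOTf and TMSOTf and still leave with fluoride at the end.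

Step 11
Reactants: 18 methyl 6-methoxy-3-phenyl-5-(triisopropylsilyloxy)-1-benzofuran-2-carboxylate
Product: 19 [6-methoxy-3-phenyl-5-(triisopropylsilyloxy)-1-benzofuran-2-yl]methanol
Conditions: i-Bu2AlH (2.5 equiv), CH2Cl2, -78 to 0 °C; aq potassium sodium tartrate
Reagents that add atoms: none
Why: Aluminium hydride reduction of an ester to the primary alcohol, a transformation that touches neither the aryl silyl ether nor the benzofuran.

Step 12
Reactants: 19 [6-methoxy-3-phenyl-5-(triisopropylsilyloxy)-1-benzofuran-2-yl]methanol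
Product: 20 2-(chloromethyl)-6-methoxy-3-phenyl-5-(triisopropylsilyloxy)-1-benzofuran
Conditions: SOCl2, pyridine, CH2Cl2, 0 °C; used at once
Reagents that add atoms: thionyl chloride, O=S(Cl)Cl
Why: Chlorodehydroxylation with thionyl chloride, fast at 0 °C for a furfuryl-type alcohol, with pyridine trapping HCl so that the labile chloride can be carried on directly.

Step 13
Reactants: 20 2-(chloromethyl)-6-methoxy-3-phenyl-5-(triisopropylsilyloxy)-1-benzofuran; 10 C2-iodo dioxolane enone
Product: 22 (2R,3aS,7aR)-6-(ArCH2)-2-isopropyl-7a-(3-phenylprop-2-yn-1-yl)-3a,7a-dihydro-1,3-benzodioxol-5(4H)-one, via benzofuranylmethylzinc chloride 21 (not isolated)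
Conditions: 20, Zn dust, LiCl, THF, rt; then 10, Pd2(dba)3 (2.5 mol %), P(2-furyl)3 (10 mol %), THF, rt
Reagents that add atoms: none
Why: Negishi coupling of an α-iodoenone with a benzylic zinc reagent, in which LiCl-assisted insertion into the chloride keeps Wurtz homocoupling low, zerovalent palladium inserts into the C2–I bond, and the zinc partner has no β-hydrogen to lose, while no stereocentre is touched.

Step 14
Reactants: 22 coupled dioxolane enone
Product: 23 (4R,5S)-2-(ArCH2)-4,5-dihydroxy-4-(3-phenylprop-2-yn-1-yl)cyclohex-2-en-1-one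
Conditions: TFA/H2O 9:1, CH2Cl2, 0 °C to rt
Reagents that add atoms: none
Why: Acid-catalysed acetal hydrolysis, which breaks only the bonds at the acetal carbon so that both ring C–O bonds and their configuration persist, while ionisation at C4 is disfavoured next to the electron-poor enone and the aryl triisopropylsilyl ether should hold.

Step 15
Reactants: 23 (4R,5S)-4,5-diol
Product: 24 (4R,5S)-2-(ArCH2)-4,5-dimethoxy-4-(3-phenylprop-2-yn-1-yl)cyclohex-2-en-1-one
Conditions: MeOTf (excess), 2,6-di-tert-butyl-4-methylpyridine, CH2Cl2, rt to 40 °C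
Reagents that add atoms: methyl trifluoromethanesulfonate, COS(=O)(=O)C(F)(F)F
Why: O-alkylation with methyl triflate buffered by a hindered non-nucleophilic pyridine, which methylates the neutral alcohols without forming an alkoxide or enolate and so should avoid E1cB loss of the C5 oxygen from the β-hydroxy ketone.

Step 16
Reactants: 24 (4R,5S)-4,5-dimethoxy enone
Product: 26 (R)-2-(ArCH2)-4,5-dimethoxy-4-(3-phenylprop-2-yn-1-yl)cyclohexa-2,5-dien-1-one, via trimethylsilyl dienol ether 25 (not isolated)
Conditions: TMSOTf, Et3N, CH2Cl2, 0 °C; crude 25, Pd(OAc)2 (1.1 equiv), MeCN, rt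
Reagents that add atoms: none
Why: Saegusa–Ito oxidation, in which the ketone can enolise only towards C6 because C2 is a fully substituted sp2 carbon, soft enolisation avoids a free enolate, and the enolate of divalent palladium loses H5 by β-hydride elimination to give the vinylogous ester, erasing C5 and leaving C4 (R) untouched.

Step 17
Reactants: 26 (R)-alkynyl dienone
Product: 27 (R)-2-(ArCH2)-4,5-dimethoxy-4-[(Z)-3-phenylprop-2-en-1-yl]cyclohexa-2,5-dien-1-one
Conditions: H2 (1 atm), Pd/CaCO3 poisoned with Pb(OAc)2, quinoline, EtOAc, rt, stopped after 1 equiv H2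
Reagents that add atoms: none
Why: Lindlar-type semihydrogenation, in which syn delivery of H2 to the alkyne on the poisoned palladium surface sets the Z geometry and the two trisubstituted ring alkenes bind too weakly to be reduced.

Step 18
Reactants: 27 (R)-Z-alkenyl dienone silyl ether
Product: 28 (R)-2-[(5-hydroxy-6-methoxy-3-phenyl-1-benzofuran-2-yl)methyl]-4,5-dimethoxy-4-[(Z)-3-phenylprop-2-en-1-yl]cyclohexa-2,5-dien-1-one (CNP0306784.1)
Conditions: Bu4NF, AcOH, THF, 0 °C
Reagents that add atoms: none
Why: Fluoride-induced cleavage of an aryl silyl ether, buffered with acetic acid so that neither the dienone nor the Z-alkene meets a basic phenoxide medium.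

Compound list
1 | 4-hydroxybenzaldehyde | O=Cc1ccc(O)cc1 | starting material
2 | phenylacetylene | C#Cc1ccccc1 | starting material
3 | phenylethynylmagnesium bromide | Br[Mg]C#Cc1ccccc1 | intermediate
4 | 4-(1-hydroxy-3-phenylprop-2-yn-1-yl)phenol (racemic) | OC(C#Cc1ccccc1)c1ccc(O)cc1 | intermediate
5 | 4-(3-phenylprop-2-yn-1-yl)phenol | Oc1ccc(CC#Cc2ccccc2)cc1 | intermediate
6 | 4-hydroxy-4-(3-phenylprop-2-yn-1-yl)cyclohexa-2,5-dien-1-one | OC1(CC#Cc2ccccc2)C=CC(=O)C=C1 | intermediate
7 | isobutyraldehyde | CC(C)C=O | starting material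
8 | 4-(1-hydroxy-2-methylpropoxy)-4-(3-phenylprop-2-yn-1-yl)cyclohexa-2,5-dien-1-one (equilibrating hemiacetal epimers) | CC(C)C(O)OC1(CC#Cc2ccccc2)C=CC(=O)C=C1 | intermediate
9 | (2R,3aS,7aR)-2-isopropyl-7a-(3-phenylprop-2-yn-1-yl)-3a,7a-dihydro-1,3-benzodioxol-5(4H)-one | O=C1C[C@@H]2O[C@@H](C(C)C)O[C@]2(CC#Cc2ccccc2)C=C1 | intermediate
10 | (2R,3aS,7aR)-6-iodo-2-isopropyl-7a-(3-phenylprop-2-yn-1-yl)-3a,7a-dihydro-1,3-benzodioxol-5(4H)-one | O=C1C[C@@H]2O[C@@H](C(C)C)O[C@]2(CC#Cc2ccccc2)C=C1I | intermediate
11 | ethyl benzoylacetate | CCOC(=O)CC(=O)c1ccccc1 | starting material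
12 | ethyl 2-chloro-3-oxo-3-phenylpropanoate (racemic) | CCOC(=O)C(Cl)C(=O)c1ccccc1 | intermediate
13 | 2-methoxyhydroquinone | COc1cc(O)ccc1O | starting material
14 | 3-chloro-6-hydroxy-7-methoxy-4-phenylcoumarin | COc1cc2oc(=O)c(Cl)c(-c3ccccc3)c2cc1O | intermediate
15 | (E)-2-chloro-3-(2,5-dihydroxy-4-methoxyphenyl)-3-phenylprop-2-enoic acid (present as its sodium salt) | OC(=O)/C(Cl)=C(/c1ccccc1)c1cc(O)c(OC)cc1O | intermediate
16 | 5-hydroxy-6-methoxy-3-phenyl-1-benzofuran-2-carboxylic acid | COc1cc2oc(C(=O)O)c(-c3ccccc3)c2cc1O | intermediate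
17 | methyl 5-hydroxy-6-methoxy-3-phenyl-1-benzofuran-2-carboxylate | COC(=O)c1oc2cc(OC)c(O)cc2c1-c1ccccc1 | intermediate
18 | methyl 6-methoxy-3-phenyl-5-(triisopropylsilyloxy)-1-benzofuran-2-carboxylate | COC(=O)c1oc2cc(OC)c(O[Si](C(C)C)(C(C)C)C(C)C)cc2c1-c1ccccc1 | intermediate
19 | [6-methoxy-3-phenyl-5-(triisopropylsilyloxy)-1-benzofuran-2-yl]methanol | OCc1oc2cc(OC)c(O[Si](C(C)C)(C(C)C)C(C)C)cc2c1-c1ccccc1 | intermediate
20 | 2-(chloromethyl)-6-methoxy-3-phenyl-5-(triisopropylsilyloxy)-1-benzofuran | ClCc1oc2cc(OC)c(O[Si](C(C)C)(C(C)C)C(C)C)cc2c1-c1ccccc1 | intermediate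
21 | {[6-methoxy-3-phenyl-5-(triisopropylsilyloxy)-1-benzofuran-2-yl]methyl}zinc chloride | Cl[Zn]Cc1oc2cc(OC)c(O[Si](C(C)C)(C(C)C)C(C)C)cc2c1-c1ccccc1 | intermediate
22 | (2R,3aS,7aR)-6-(ArCH2)-2-isopropyl-7a-(3-phenylprop-2-yn-1-yl)-3a,7a-dihydro-1,3-benzodioxol-5(4H)-one | O=C1C[C@@H]2O[C@@H](C(C)C)O[C@]2(CC#Cc2ccccc2)C=C1Cc1oc2cc(OC)c(O[Si](C(C)C)(C(C)C)C(C)C)cc2c1-c1ccccc1 | intermediate
23 | (4R,5S)-2-(ArCH2)-4,5-dihydroxy-4-(3-phenylprop-2-yn-1-yl)cyclohex-2-en-1-one | O=C1C[C@H](O)[C@@](O)(CC#Cc2ccccc2)C=C1Cc1oc2cc(OC)c(O[Si](C(C)C)(C(C)C)C(C)C)cc2c1-c1ccccc1 | intermediate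
24 | (4R,5S)-2-(ArCH2)-4,5-dimethoxy-4-(3-phenylprop-2-yn-1-yl)cyclohex-2-en-1-one | O=C1C[C@H](OC)[C@@](OC)(CC#Cc2ccccc2)C=C1Cc1oc2cc(OC)c(O[Si](C(C)C)(C(C)C)C(C)C)cc2c1-c1ccccc1 | intermediate
25 | C1-O-trimethylsilyl dienol ether of 24 (C6=C1 and C2=C3 double bonds; C4 R, C5 S) | C[Si](C)(C)OC1=C[C@H](OC)[C@@](OC)(CC#Cc2ccccc2)C=C1Cc1oc2cc(OC)c(O[Si](C(C)C)(C(C)C)C(C)C)cc2c1-c1ccccc1 | intermediate
26 | (R)-2-(ArCH2)-4,5-dimethoxy-4-(3-phenylprop-2-yn-1-yl)cyclohexa-2,5-dien-1-one | O=C1C=C(OC)[C@@](OC)(CC#Cc2ccccc2)C=C1Cc1oc2cc(OC)c(O[Si](C(C)C)(C(C)C)C(C)C)cc2c1-c1ccccc1 | intermediate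
27 | (R)-2-(ArCH2)-4,5-dimethoxy-4-[(Z)-3-phenylprop-2-en-1-yl]cyclohexa-2,5-dien-1-one | O=C1C=C(OC)[C@@](OC)(C/C=C\c2ccccc2)C=C1Cc1oc2cc(OC)c(O[Si](C(C)C)(C(C)C)C(C)C)cc2c1-c1ccccc1 | intermediate
28 | (R)-2-[(5-hydroxy-6-methoxy-3-phenyl-1-benzofuran-2-yl)methyl]-4,5-dimethoxy-4-[(Z)-3-phenylprop-2-en-1-yl]cyclohexa-2,5-dien-1-one | COC1=CC(=O)C(Cc2oc3cc(OC)c(O)cc3c2-c2ccccc2)=C[C@@]1(C/C=C\c1ccccc1)OC | target

Total step count: 18.
Longest linear sequence: 13 steps (steps 6 to 18, from ethyl benzoylacetate); the carbocycle branch (steps 1 to 5) joins at step 13.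

Steps most likely to fail

Step 15, double O-methylation.
- What may go wrong: the hindered tertiary C4 hydroxyl may alkylate too slowly, and long exposure may cause loss of the C5 oxygen by β-elimination.
- The fallback sets out from 23 and comes back at 26; it raises the oxidation level before any alkylation.
- The periodinane 1,1,1-triacetoxy-1,2-benziodoxol-3(1H)-one in CH2Cl2 should oxidise only the secondary C5 carbinol of 23 and give the enolised 1,3-diketone F1.
- TMSCHN2 in toluene/MeOH should convert this vinylogous acid into the 4-hydroxy-5-methoxy dienone F2. The site of O-methylation has to be verified at this point.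
- In F2 no β-leaving group remains, so the tertiary hydroxyl can be methylated with MeI/Ag2O to give 26. This path also bypasses step 16.

Step 16, dehydrogenation.
- What may go wrong: the palladium enolate may be intercepted by the nearby alkyne through carbopalladation, or it may expel methoxide instead of hydride.
- The fallback sets out from 24 and comes back at 26; it avoids palladium.
- Crude 25, made as in the route, is treated with PhSeCl in CH2Cl2 at -78 °C, with attack expected anti to the neighbouring C5 methoxy group, to give the 6-phenylselanyl ketone F3.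
- H2O2 and pyridine in CH2Cl2 at 0 °C oxidise it to the selenoxide F4, which should undergo syn elimination with H5 in the flask and deliver 26.

Step 4, desymmetrisation.
- What may go wrong: hemiacetal formation at the tertiary hydroxyl may be sluggish, or the discrimination between the two enone arms may be insufficient.
- The fallback sets out from 6 and comes back at 9; it changes both nucleophile and catalyst class.
- PhB(OH)2 and 6, with a cinchona-derived tertiary amine thiourea and 4 Å MS in toluene, should form a boronic acid hemiester on the C4 oxygen. Its B–OH then adds to C5 under bifunctional catalysis and gives the cis-fused phenylboronate F5.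
- Exchange with pinacol releases the (4R,5S)-diol F6.
- F6 is re-acetalised with 7, pyridinium p-toluenesulfonate and MgSO4 in CH2Cl2 to give the thermodynamically preferred exo acetal 9.

Further compounds
F1 | step 15 | enolised 1,3-diketone, (R)-2-(ArCH2)-4,5-dihydroxy-4-(3-phenylprop-2-yn-1-yl)cyclohexa-2,5-dien-1-one | O=C1C=C(O)[C@@](O)(CC#Cc2ccccc2)C=C1Cc1oc2cc(OC)c(O[Si](C(C)C)(C(C)C)C(C)C)cc2c1-c1ccccc1
F2 | step 15 | 4-hydroxy-5-methoxy dienone, (R)-2-(ArCH2)-4-hydroxy-5-methoxy-4-(3-phenylprop-2-yn-1-yl)cyclohexa-2,5-dien-1-one | O=C1C=C(OC)[C@@](O)(CC#Cc2ccccc2)C=C1Cc1oc2cc(OC)c(O[Si](C(C)C)(C(C)C)C(C)C)cc2c1-c1ccccc1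
F3 | step 16 | 6-phenylselanyl ketone, 24 with SePh on C6 trans to the C5 methoxy group | O=C1[C@@H]([Se]c3ccccc3)[C@H](OC)[C@@](OC)(CC#Cc2ccccc2)C=C1Cc1oc2cc(OC)c(O[Si](C(C)C)(C(C)C)C(C)C)cc2c1-c1ccccc1
F4 | step 16 | selenoxide of F3 (selenium configuration undefined) | O=C1[C@@H]([Se](=O)c3ccccc3)[C@H](OC)[C@@](OC)(CC#Cc2ccccc2)C=C1Cc1oc2cc(OC)c(O[Si](C(C)C)(C(C)C)C(C)C)cc2c1-c1ccccc1
F5 | step 4 | cis-fused phenylboronate, (3aS,7aR)-2-phenyl-7a-(3-phenylprop-2-yn-1-yl)-3a,7a-dihydro-1,3,2-benzodioxaborol-5(4H)-one | O=C1C[C@@H]2OB(c3ccccc3)O[C@]2(CC#Cc2ccccc2)C=C1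
F6 | step 4 | (4R,5S)-diol, (4R,5S)-4,5-dihydroxy-4-(3-phenylprop-2-yn-1-yl)cyclohex-2-en-1-one | O=C1C[C@H](O)[C@@](O)(CC#Cc2ccccc2)C=C1
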